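**Plan**

- Retrosynthesis (labdane numbering): cut the O15 ester and unmask the C19 acid; remove the C4 methyl (reductive methylation of a C3=C4 enoate); cut C1–C2 and C5–C10 together by a retro-[4+2], which opens both rings to an acyclic tetraene ester; then cut C3–C4 (vinyl), C4–C19 and C8–C9 back to (R)-citronellol.
- Enabling feature: C2=C3–C4(CO2R)=C5 is a 2-alkoxycarbonyl-1,3-diene and C10(=C1H2)CH3 is an isopropenyl dienophile on C9. The C6–C7–C8–C9 tether makes them a 1,7,9-decatriene, so one cycloaddition closes ring A directly and ring B through the tether, and leaves the C3=C4 enoate needed for the C4 quaternary centre.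
- Forward: citronellol → (E)-allylic alcohol → Sharpless epoxide → C8–C9 bond by invertive epoxide opening → isopropenyl group by Corey–Winter olefination → alkynoate → (Z)-2-ethenyl enoate → thermal intramolecular Diels–Alder reaction (rings A and B) → Li/NH3/MeI at C4 → ester at O15 → release of the C19 acid.
- Stereochemistry: C13 from (R)-citronellol; C9 from the Sharpless epoxidation (D-tartrate) followed by SN2 inversion; C5 and C10 from C9 in the cycloaddition (chair-like anti transition state, side chain equatorial); C4 by methylation of the ester enolate opposite the angular methyl; C2' from (R)-2-methylbutanoic acid.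

Key step: step 12

Remark: labdane numbering (C17 = methylidene carbon, C19 = carboxyl carbon, C20 = angular methyl, C2' = stereocentre of the acyl group) is used for all intermediates; (R)-2-methylbutanoic acid, D-(−)-diethyl tartrate and 2-(trimethylsilyl)ethyl chloroformate are taken to be purchasable.

**Route**

Step 1
Reactants: 1 (R)-citronellol
Product: 2 tert-butyl{[(3R)-3,7-dimethyloct-6-en-1-yl]oxy}dimethylsilane
Conditions: TBSCl, imidazole, DMF, 0 °C → rt
Reagents that add atoms: tert-butyldimethylsilyl chloride, CC(C)(C)[Si](C)(C)Cl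
Why: Standard imidazole-assisted silylation masks O15 through the organometallic and dissolving-metal steps; the C13 stereocentre is carried over unchanged from (R)-citronellol.

Step 2
Reactants: 2 silyl ether
Product: 3 (2E,6R)-8-[(tert-butyldimethylsilyl)oxy]-2,6-dimethyloct-2-en-1-ol
Conditions: SeO2 (0.3 equiv), t-BuOOH (decane), salicylic acid (cat.), CH2Cl2, 0 °C → rt
Reagents that add atoms: tert-butyl hydroperoxide, CC(C)(C)OO (oxygen relayed by catalytic selenium dioxide, O=[Se]=O)
Why: Riley–Sharpless allylic oxidation (ene reaction with SeO2, then [2,3]-sigmatropic shift) hydroxylates the (E)-methyl group of a trisubstituted prenyl terminus, so the (E)-2-methyl allylic alcohol should form selectively.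

Step 3
Reactants: 3 allylic alcohol
Product: 4 {(2R,3R)-3-[(3R)-5-[(tert-butyldimethylsilyl)oxy]-3-methylpentyl]-2-methyloxiran-2-yl}methanol
Conditions: Ti(OiPr)4 (10 mol %), D-(−)-diethyl tartrate (12 mol %), t-BuOOH (decane), 4 Å MS, CH2Cl2, −20 °C
Reagents that add atoms: tert-butyl hydroperoxide, CC(C)(C)OO
Why: Katsuki–Sharpless asymmetric epoxidation, for which (E)-2-methylalk-2-en-1-ols are among the best substrates; the D-tartrate should give the (2R,3R)-epoxide under reagent control, which fixes C9 (to be inverted in step 5) and, temporarily, C10.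

Step 4
Reactants: 5 1-(trimethylsilyl)propyne; 6 2,3-dibromoprop-1-ene
Product: 8 (5-bromohex-5-en-1-yn-1-yl)trimethylsilane, via 3-lithio-1-(trimethylsilyl)propyne 7 (not isolated)
Conditions: 5, n-BuLi, TMEDA, THF, −20 °C; then 6, −78 °C → rt
Reagents that add atoms: none
Why: Propargylic lithiation of the silylpropyne and SN2 alkylation at the allylic CH2Br of the dibromide; the silyl group keeps the anion propargylic and the vinylic bromide is inert.

Step 5
Reactants: 4 epoxy alcohol; 8 alkenyl bromide
Product: 10 (2S,3R)-3-[(3R)-5-[(tert-butyldimethylsilyl)oxy]-3-methylpentyl]-2-methyl-4-methylidene-8-(trimethylsilyl)oct-7-yne-1,2-diol, via [6-(trimethylsilyl)hex-1-en-5-yn-2-yl]magnesium bromide 9 (not isolated)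
Conditions: 8, Mg, THF, 45 °C (3.5 equiv of 9); CuI (0.3 equiv), then 4, THF, −30 → 0 °C; aq. NH4Cl
Reagents that add atoms: none
Why: Copper-catalysed Grignard opening of a 2,3-epoxy alcohol; C10 is fully substituted, so the alkenyl group should attack C9 in an SN2 manner anti to the C–O bond, and this inversion creates the C9 stereocentre with all three carbon substituents in place.

Step 6
Reactants: 10 diol
Product: 11 (4S)-4-{(3R,6R)-1-[(tert-butyldimethylsilyl)oxy]-3-methyl-7-methylidene-11-(trimethylsilyl)undec-10-yn-6-yl}-4-methyl-1,3-dioxolane-2-thione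
Conditions: 1,1'-thiocarbonyldiimidazole, DMAP (cat.), toluene, 80 °C
Reagents that add atoms: 1,1'-thiocarbonyldiimidazole, S=C(n1ccnc1)n1ccnc1
Why: Formation of the five-membered cyclic thionocarbonate of a 1,2-diol (first stage of the Corey–Winter olefination); no stereocentre is touched.

Step 7
Reactants: 11 thionocarbonate
Product: 12 tert-butyldimethyl{[(3R,6S)-3-methyl-7-methylidene-6-(prop-1-en-2-yl)-11-(trimethylsilyl)undec-10-yn-1-yl]oxy}silane
Conditions: 1,3-dimethyl-2-phenyl-1,3,2-diazaphospholidine (3 equiv), THF, 40 °C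
Reagents that add atoms: none
Why: Corey–Winter olefination (Corey–Hopkins variant): thiophilic attack of phosphorus and cycloelimination of CO2 place the new double bond exactly between C10 and C1, which avoids the regiochemical ambiguity of dehydrating the tertiary alcohol and leaves the doubly allylic C9–H untouched.

Step 8
Reactants: 12 alkynylsilane
Product: 13 tert-butyldimethyl{[(3R,6S)-3-methyl-7-methylidene-6-(prop-1-en-2-yl)undec-10-yn-1-yl]oxy}silane
Conditions: K2CO3, MeOH, rt
Reagents that add atoms: none
Why: Carbonate-catalysed methanolysis of the alkynyl C–Si bond; the silyl ether and the skipped diene are inert.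

Step 9
Reactants: 13 terminal alkyne
Product: 15 2-(trimethylsilyl)ethyl (7S,10R)-12-[(tert-butyldimethylsilyl)oxy]-10-methyl-6-methylidene-7-(prop-1-en-2-yl)dodec-2-ynoate, via lithium acetylide 14 (not isolated)
Conditions: n-BuLi (1.0 equiv), THF, −78 °C; then ClCO2CH2CH2SiMe3, −78 → −20 °C
Reagents that add atoms: 2-(trimethylsilyl)ethyl chloroformate, C[Si](C)(C)CCOC(Cl)=O
Why: One equivalent of base at −78 °C deprotonates only the alkyne (not the doubly allylic C9–H), and C-acylation of the acetylide with a chloroformate gives the alkynoate; the 2-(trimethylsilyl)ethyl ester is removable by fluoride at the end without touching the O15 ester.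

Step 10
Reactants: 15 alkynoate
Product: 16 2-(trimethylsilyl)ethyl (2E,7S,10R)-12-[(tert-butyldimethylsilyl)oxy]-10-methyl-6-methylidene-7-(prop-1-en-2-yl)-2-(tributylstannyl)dodec-2-enoate
Conditions: Bu3SnH (1.1 equiv), Pd(PPh3)4 (2 mol %), THF, 0 °C → rt
Reagents that add atoms: tributyltin hydride, CCCC[SnH](CCCC)CCCC
Why: Syn-hydrostannation of a 2-alkynoate under zerovalent-palladium catalysis puts tin on the α-carbon (C4) and hydrogen on C5 on the same side, so C6 ends cis to the ester, the geometry the diene needs; the isolated 1,1-disubstituted alkenes do not react.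

Step 11
Reactants: 16 stannane
Product: 17 2-(trimethylsilyl)ethyl (2Z,7S,10R)-12-[(tert-butyldimethylsilyl)oxy]-2-ethenyl-10-methyl-6-methylidene-7-(prop-1-en-2-yl)dodec-2-enoate
Conditions: vinyl bromide (1 M in THF, 3 equiv), Pd2(dba)3 (2.5 mol %), P(2-furyl)3, CuI (0.2 equiv), NMP, 50 °C
Reagents that add atoms: vinyl bromide, C=CBr
Why: Stille coupling with retention of alkene geometry, accelerated by CuI for the hindered α-stannyl enoate, should give the diene with the tether on the outside of its s-cis form.

Step 12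
Reactants: 17 tetraene ester
Product: 18 2-(trimethylsilyl)ethyl (4aS,5R,8aS)-5-[(3R)-5-[(tert-butyldimethylsilyl)oxy]-3-methylpentyl]-4a-methyl-6-methylidene-3,4,4a,5,6,7,8,8a-octahydronaphthalene-1-carboxylate
Conditions: BHT (0.1 equiv), degassed toluene (0.005 M), sealed tube, 175 °C
Reagents that add atoms: none
Why: A thermal, concerted but asynchronous [4+2] cycloaddition (type 1 intramolecular Diels–Alder reaction of a 1,7,9-decatriene) joins the ester-bearing diene C2=C3–C4=C5 to the isopropenyl dienophile C10=C1 with inverse-electron-demand character; the closest known reaction type is the thermal cyclisation of unactivated 1,7,9-decatrienes and of 2-alkoxycarbonyl-1,3-dienes to octalins. Ring A (C1, C2, C3, C4, C5, C10) is closed by the cycloaddition itself and ring B (C5 to C10 through the C6–C9 tether) arises in the fused mode, the bridged mode being excluded by the four-carbon tether. The quaternary C10 and C5 are set in one event, and trans fusion is expected from the chair-like anti transition state, the syn alternative being more crowded because the tether must fold under the diene face next to the C4 ester. The absolute sense of C5 and C10 is controlled by C9, whose side chain should lie pseudo-equatorial and anti to the forming C10–C5 bond with C9–H eclipsing C10=C1 (least A(1,3) strain), which puts the side chain cis to C20 as in the target. The step needs π-facial selectivity (from C9), trans over cis fusion, a diene with the tether on its outside (secured by steps 10 and 11) and chemoselectivity against the C8=C17 alkene, which cannot reach the diene through a two-atom link. Lewis acids are avoided because a polarised pathway would favour bonding of C1 to C5, and BHT with high dilution should suppress oligomerisation of the diene.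

Step 13
Reactants: 18 octalin enoate
Product: 20 2-(trimethylsilyl)ethyl (1R,4aS,5R,8aS)-5-[(3R)-5-[(tert-butyldimethylsilyl)oxy]-3-methylpentyl]-1,4a-dimethyl-6-methylidenedecahydronaphthalene-1-carboxylate, via lithium ester enolate 19 (not isolated)
Conditions: Li (2.2 equiv), NH3(l)/THF, t-BuOH (1.0 equiv), −78 °C; then MeI, −78 → −33 °C
Reagents that add atoms: iodomethane, CI
Why: Dissolving-metal reduction of the conjugated ester (proton from t-BuOH to C3) gives the exocyclic ester enolate, which should be methylated from the face opposite the axial C10 methyl, so the ester ends axial and cis to C20 (Coates–Shaw type reductive alkylation); isolated alkenes and both silyl groups survive.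

Step 14
Reactants: 20 silyl ether
Product: 21 2-(trimethylsilyl)ethyl (1R,4aS,5R,8aS)-5-[(3R)-5-hydroxy-3-methylpentyl]-1,4a-dimethyl-6-methylidenedecahydronaphthalene-1-carboxylate
Conditions: HF·pyridine, pyridine, THF, 0 °C → rt
Reagents that add atoms: none
Why: Buffered HF cleaves the primary silyl ether without free fluoride ion, so the 2-(trimethylsilyl)ethyl ester and the exocyclic alkene should be retained.

Step 15
Reactants: 21 alcohol; 22 (R)-2-methylbutanoic acid
Product: 23 2-(trimethylsilyl)ethyl (1R,4aS,5R,8aS)-1,4a-dimethyl-6-methylidene-5-{(3R)-3-methyl-5-[(2R)-2-methylbutanoyloxy]pentyl}decahydronaphthalene-1-carboxylate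
Conditions: EDC·HCl, DMAP (0.1 equiv), CH2Cl2, 0 °C → rt
Reagents that add atoms: none
Why: Steglich-type carbodiimide esterification of the unhindered primary alcohol at 0 °C with little DMAP, conditions under which the α-stereocentre of the acid should not epimerise.

Step 16
Reactants: 23 diester
Product: 24 (1R,4aS,5R,8aS)-1,4a-dimethyl-6-methylidene-5-{(3R)-3-methyl-5-[(2R)-2-methylbutanoyloxy]pentyl}decahydronaphthalene-1-carboxylic acid (target)
Conditions: TBAF (1 M in THF), THF, 0 °C → rt; aq. NH4Cl
Reagents that add atoms: none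
Why: Fluoride attacks silicon and triggers β-elimination (ethene, Me3SiF), which frees the hindered axial acid without nucleophilic attack at either carbonyl, so the O15 ester and all stereocentres remain.

**Compound list**

1 | (R)-citronellol | CC(C)=CCC[C@@H](C)CCO | starting material
2 | tert-butyl{[(3R)-3,7-dimethyloct-6-en-1-yl]oxy}dimethylsilane | CC(C)=CCC[C@@H](C)CCO[Si](C)(C)C(C)(C)C | intermediate
3 | (2E,6R)-8-[(tert-butyldimethylsilyl)oxy]-2,6-dimethyloct-2-en-1-ol | OC/C(C)=C/CC[C@@H](C)CCO[Si](C)(C)C(C)(C)C | intermediate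
4 | {(2R,3R)-3-[(3R)-5-[(tert-butyldimethylsilyl)oxy]-3-methylpentyl]-2-methyloxiran-2-yl}methanol | CC(C)(C)[Si](C)(C)OCC[C@H](C)CC[C@H]1O[C@]1(C)CO | intermediate
5 | 1-(trimethylsilyl)propyne | CC#C[Si](C)(C)C | starting material
6 | 2,3-dibromoprop-1-ene | C=C(Br)CBr | starting material
7 | 3-lithio-1-(trimethylsilyl)propyne | [Li]CC#C[Si](C)(C)C | intermediate (not isolated)
8 | (5-bromohex-5-en-1-yn-1-yl)trimethylsilane | C=C(Br)CCC#C[Si](C)(C)C | intermediate
9 | [6-(trimethylsilyl)hex-1-en-5-yn-2-yl]magnesium bromide | C=C([Mg]Br)CCC#C[Si](C)(C)C | intermediate (not isolated)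
10 | (2S,3R)-3-[(3R)-5-[(tert-butyldimethylsilyl)oxy]-3-methylpentyl]-2-methyl-4-methylidene-8-(trimethylsilyl)oct-7-yne-1,2-diol | C[Si](C)(C)C#CCCC(=C)[C@@H](CC[C@@H](C)CCO[Si](C)(C)C(C)(C)C)[C@](C)(O)CO | intermediate
11 | (4S)-4-{(3R,6R)-1-[(tert-butyldimethylsilyl)oxy]-3-methyl-7-methylidene-11-(trimethylsilyl)undec-10-yn-6-yl}-4-methyl-1,3-dioxolane-2-thione | C[Si](C)(C)C#CCCC(=C)[C@@H](CC[C@@H](C)CCO[Si](C)(C)C(C)(C)C)[C@@]1(C)COC(=S)O1 | intermediate
12 | tert-butyldimethyl{[(3R,6S)-3-methyl-7-methylidene-6-(prop-1-en-2-yl)-11-(trimethylsilyl)undec-10-yn-1-yl]oxy}silane | C[Si](C)(C)C#CCCC(=C)[C@@H](CC[C@@H](C)CCO[Si](C)(C)C(C)(C)C)C(C)=C | intermediate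
13 | tert-butyldimethyl{[(3R,6S)-3-methyl-7-methylidene-6-(prop-1-en-2-yl)undec-10-yn-1-yl]oxy}silane | C#CCCC(=C)[C@@H](CC[C@@H](C)CCO[Si](C)(C)C(C)(C)C)C(C)=C | intermediate
14 | lithium acetylide of 13 | [Li]C#CCCC(=C)[C@@H](CC[C@@H](C)CCO[Si](C)(C)C(C)(C)C)C(C)=C | intermediate (not isolated)
15 | 2-(trimethylsilyl)ethyl (7S,10R)-12-[(tert-butyldimethylsilyl)oxy]-10-methyl-6-methylidene-7-(prop-1-en-2-yl)dodec-2-ynoate | C[Si](C)(C)CCOC(=O)C#CCCC(=C)[C@@H](CC[C@@H](C)CCO[Si](C)(C)C(C)(C)C)C(C)=C | intermediate
16 | 2-(trimethylsilyl)ethyl (2E,7S,10R)-12-[(tert-butyldimethylsilyl)oxy]-10-methyl-6-methylidene-7-(prop-1-en-2-yl)-2-(tributylstannyl)dodec-2-enoate | CCCC[Sn](CCCC)(CCCC)/C(C(=O)OCC[Si](C)(C)C)=C/CCC(=C)[C@@H](CC[C@@H](C)CCO[Si](C)(C)C(C)(C)C)C(C)=C | intermediate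
17 | 2-(trimethylsilyl)ethyl (2Z,7S,10R)-12-[(tert-butyldimethylsilyl)oxy]-2-ethenyl-10-methyl-6-methylidene-7-(prop-1-en-2-yl)dodec-2-enoate | C=C/C(C(=O)OCC[Si](C)(C)C)=C/CCC(=C)[C@@H](CC[C@@H](C)CCO[Si](C)(C)C(C)(C)C)C(C)=C | intermediate
18 | 2-(trimethylsilyl)ethyl (4aS,5R,8aS)-5-[(3R)-5-[(tert-butyldimethylsilyl)oxy]-3-methylpentyl]-4a-methyl-6-methylidene-3,4,4a,5,6,7,8,8a-octahydronaphthalene-1-carboxylate | C=C1CC[C@H]2[C@@](C)(CCC=C2C(=O)OCC[Si](C)(C)C)[C@@H]1CC[C@@H](C)CCO[Si](C)(C)C(C)(C)C | intermediate
19 | lithium enolate (O-lithio ketene acetal) of the C3,C4-dihydro ester of 18 | C=C1CC[C@H]2[C@@](C)(CCCC2=C(O[Li])OCC[Si](C)(C)C)[C@@H]1CC[C@@H](C)CCO[Si](C)(C)C(C)(C)C | intermediate (not isolated)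
20 | 2-(trimethylsilyl)ethyl (1R,4aS,5R,8aS)-5-[(3R)-5-[(tert-butyldimethylsilyl)oxy]-3-methylpentyl]-1,4a-dimethyl-6-methylidenedecahydronaphthalene-1-carboxylate | C=C1CC[C@H]2[C@@](C)(CCC[C@@]2(C)C(=O)OCC[Si](C)(C)C)[C@@H]1CC[C@@H](C)CCO[Si](C)(C)C(C)(C)C | intermediate
21 | 2-(trimethylsilyl)ethyl (1R,4aS,5R,8aS)-5-[(3R)-5-hydroxy-3-methylpentyl]-1,4a-dimethyl-6-methylidenedecahydronaphthalene-1-carboxylate | C=C1CC[C@H]2[C@@](C)(CCC[C@@]2(C)C(=O)OCC[Si](C)(C)C)[C@@H]1CC[C@@H](C)CCO | intermediate
22 | (R)-2-methylbutanoic acid | CC[C@@H](C)C(=O)O | starting material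
23 | 2-(trimethylsilyl)ethyl (1R,4aS,5R,8aS)-1,4a-dimethyl-6-methylidene-5-{(3R)-3-methyl-5-[(2R)-2-methylbutanoyloxy]pentyl}decahydronaphthalene-1-carboxylate | C=C1CC[C@H]2[C@@](C)(CCC[C@@]2(C)C(=O)OCC[Si](C)(C)C)[C@@H]1CC[C@@H](C)CCOC(=O)[C@H](C)CC | intermediate
24 | (1R,4aS,5R,8aS)-1,4a-dimethyl-6-methylidene-5-{(3R)-3-methyl-5-[(2R)-2-methylbutanoyloxy]pentyl}decahydronaphthalene-1-carboxylic acid | C=C1CC[C@H]2[C@@](C)(CCC[C@@]2(C)C(=O)O)[C@@H]1CC[C@@H](C)CCOC(=O)[C@H](C)CC | target

**Step count and risks**

Total steps: 16. Longest linear sequence: 15 (steps 1–3 and 5–16; step 4 makes the side fragment).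

Steps most likely to fail:

1. Step 12 (cycloaddition). What may go wrong: insufficient discrimination between the two π-faces of the dienophile by C9 (the equatorial side chain nearly eclipses the C8 methylidene group, which narrows the preference), competing closure through the syn transition state to the cis-fused system, and thermal oligomerisation of the electron-poor diene before it cyclises. Fallback: from 17, returning at 18, the concerted thermal closure is replaced by a metal-templated, stepwise [4+2]. A cationic monovalent-rhodium catalyst ([Rh(cod)Cl]2 with AgSbF6 and P[OCH(CF3)2]3 in 2,2,2-trifluoroethanol, 25–55 °C) binds diene and alkene, closes a rhodacycle by oxidative cyclisation and releases the octalin by reductive elimination, as in the known rhodium-catalysed cyclisation of unactivated diene-enes. It runs far cooler, which should widen the gap between the diastereomeric pathways and suppress oligomerisation. No new compound is made (F0).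

2. Step 5 (epoxide opening). What may go wrong: slow SN2 attack of an α-branched alkenyl nucleophile at C9 next to the fully substituted epoxide carbon, with competing halohydrin formation by magnesium halide or epoxide migration. Fallback: from 4, returning at 12, the alkenyl nucleophile is replaced by a slim alkynyl one and the methylidene branch is built afterwards. Epoxide 4 is opened at C9 with diethylaluminium (trimethylsilyl)acetylide (from (trimethylsilyl)acetylene, n-BuLi and Et2AlCl, toluene, 0 °C; delivery from the aluminium alkoxide, inversion) to (2S,3R)-3-[(3R)-5-[(tert-butyldimethylsilyl)oxy]-3-methylpentyl]-2-methyl-5-(trimethylsilyl)pent-4-yne-1,2-diol F1. Thiocarbonyldiimidazole converts it into (4S)-4-{(3R,6R)-1-[(tert-butyldimethylsilyl)oxy]-3-methyl-8-(trimethylsilyl)oct-7-yn-6-yl}-4-methyl-1,3-dioxolane-2-thione F2, and Corey–Winter elimination gives tert-butyldimethyl{[(3R,6S)-3-methyl-6-(prop-1-en-2-yl)-8-(trimethylsilyl)oct-7-yn-1-yl]oxy}silane F3. K2CO3 in MeOH frees tert-butyldimethyl{[(3R,6S)-3-methyl-6-(prop-1-en-2-yl)oct-7-yn-1-yl]oxy}silane F4. Normant carbocupration of F4 with [4-(trimethylsilyl)but-3-yn-1-yl]copper–MgBr2 (from the Grignard reagent of (4-bromobut-1-yn-1-yl)trimethylsilane and CuBr·SMe2, Et2O/Me2S, −25 °C → rt) adds the alkyl group to the internal alkyne carbon (C8) and, after protonolysis, gives 12.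

3. Step 11 (Stille coupling). What may go wrong: slow transmetalation of the hindered α-stannyl enoate, leading to protodestannylation, homocoupling or loss of alkene geometry. Fallback: from 16, returning at 17, the coupling polarity is reversed. Iododestannylation of 16 (I2, CH2Cl2, 0 °C, retention) gives 2-(trimethylsilyl)ethyl (2E,7S,10R)-12-[(tert-butyldimethylsilyl)oxy]-2-iodo-10-methyl-6-methylidene-7-(prop-1-en-2-yl)dodec-2-enoate F5, which is coupled with potassium vinyltrifluoroborate (PdCl2(dppf), Cs2CO3, THF/H2O, 60 °C; Suzuki–Miyaura coupling, retention) to give 17.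

Further compounds
F0 | step 12 | none | none
F1 | step 5 | (2S,3R)-3-[(3R)-5-[(tert-butyldimethylsilyl)oxy]-3-methylpentyl]-2-methyl-5-(trimethylsilyl)pent-4-yne-1,2-diol | C[Si](C)(C)C#C[C@@H](CC[C@@H](C)CCO[Si](C)(C)C(C)(C)C)[C@](C)(O)CO
F2 | step 5 | (4S)-4-{(3R,6R)-1-[(tert-butyldimethylsilyl)oxy]-3-methyl-8-(trimethylsilyl)oct-7-yn-6-yl}-4-methyl-1,3-dioxolane-2-thione | C[Si](C)(C)C#C[C@@H](CC[C@@H](C)CCO[Si](C)(C)C(C)(C)C)[C@@]1(C)COC(=S)O1
F3 | step 5 | tert-butyldimethyl{[(3R,6S)-3-methyl-6-(prop-1-en-2-yl)-8-(trimethylsilyl)oct-7-yn-1-yl]oxy}silane | C[Si](C)(C)C#C[C@@H](CC[C@@H](C)CCO[Si](C)(C)C(C)(C)C)C(C)=C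
F4 | step 5 | tert-butyldimethyl{[(3R,6S)-3-methyl-6-(prop-1-en-2-yl)oct-7-yn-1-yl]oxy}silane | C#C[C@@H](CC[C@@H](C)CCO[Si](C)(C)C(C)(C)C)C(C)=C
F5 | step 11 | 2-(trimethylsilyl)ethyl (2E,7S,10R)-12-[(tert-butyldimethylsilyl)oxy]-2-iodo-10-methyl-6-methylidene-7-(prop-1-en-2-yl)dodec-2-enoate | I/C(C(=O)OCC[Si](C)(C)C)=C/CCC(=C)[C@@H](CC[C@@H](C)CCO[Si](C)(C)C(C)(C)C)C(C)=C
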